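**Assumptions:** (S)-Liquiritigenin, (2S)-7,4'-dihydroxyflavanone, is bought as the single natural enantiomer. The 7-allyloxy Claisen rearrangement favours C8 over C6, and the minor C6 isomer is removed by chromatography.

## Retrosynthetic overview
- Sophoranone is 8,3',5'-triprenyl-liquiritigenin, so the target is disconnected to (S)-liquiritigenin (1). This supplies the intact flavanone (both rings, including the ring O–C2 bond) and C2 with the correct (S) configuration. No ring is formed in the route.
- The three prenyl groups come from the allyl analogue 9 by one cross-metathesis with 2-methyl-2-butene.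
- The three aryl C–C bonds (C8, C3', C5') form by aromatic Claisen [3,3] rearrangements of aryl allyl ethers.
- The Claisen steps are done in two rounds. Round 1 does C8 and C3' together. Round 2 does C5' after the more acidic 7-OH is masked as its MOM ether.

## Route

**Step 1**
Reactants: **1** (2S)-7,4'-dihydroxyflavanone (liquiritigenin); **2** allyl bromide
Product: **3** (2S)-7-allyloxy-2-(4-allyloxyphenyl)chroman-4-one
Conditions: **2** (2.5 equiv), K2CO3 (2.5 equiv), acetone, 50 °C
Reagents that add atoms: allyl bromide, C=CCBr
Why: Williamson etherification of both phenols. The 7-phenoxide, with its para carbonyl, stabilises C2–O against ring opening, and C2 is untouched.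

**Step 2**
Reactants: **3**
Product: **4** (2S)-8-allyl-2-(3-allyl-4-hydroxyphenyl)-7-hydroxychroman-4-one
Conditions: PhNEt2, 200 °C (microwave), 1 h
Reagents that add atoms: none
Why: Aromatic Claisen [3,3] rearrangement of both aryl allyl ethers. The 7-O-allyl group migrates to the ortho C8 and the 4'-O-allyl group to C3'. C2 is not involved, so its configuration is retained.

**Step 3**
Reactants: **4**; **5** chloromethyl methyl ether (MOMCl)
Product: **6** (2S)-8-allyl-2-(3-allyl-4-hydroxyphenyl)-7-(methoxymethoxy)chroman-4-one
Conditions: **5** (1.0 equiv), K2CO3 (1.0 equiv), acetone, 0 °C to rt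
Reagents that add atoms: MOMCl, COCCl
Why: Chemoselective O-alkylation. The 7-OH is a vinylogous acid (pKa about 7.5) and is deprotonated in preference to the 4'-OH (pKa about 10), so it is the one masked as MOM.

**Step 4**
Reactants: **6**; **2** allyl bromide
Product: **7** (2S)-8-allyl-2-(3-allyl-4-allyloxyphenyl)-7-(methoxymethoxy)chroman-4-one
Conditions: **2** (1.5 equiv), K2CO3, acetone, 55 °C
Reagents that add atoms: allyl bromide, C=CCBr
Why: Williamson etherification of the only free phenol, the 4'-OH.

**Step 5**
Reactants: **7**
Product: **8** (2S)-8-allyl-2-(3,5-diallyl-4-hydroxyphenyl)-7-(methoxymethoxy)chroman-4-one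
Conditions: PhNEt2, 200 °C (microwave), 1 h
Reagents that add atoms: none
Why: Claisen [3,3] rearrangement of the 4'-O-allyl ether into the remaining free ortho position C5'. The MOM aryl ether is stable to heat, so C7 cannot rearrange, and C2 is unchanged.

**Step 6**
Reactants: **8**
Product: **9** (2S)-8-allyl-2-(3,5-diallyl-4-hydroxyphenyl)-7-hydroxychroman-4-one
Conditions: 2 M HCl, THF/MeOH (1:1), 45 °C, 4 h
Reagents that add atoms: none (HCl and MeOH leave as MeOCH2OMe)
Why: Acid hydrolysis of the MOM acetal. Flavanones tolerate acid without ring opening or racemisation, and the allyl groups are inert, which is why MOM removal comes before prenyl formation. The prenyl groups would be acid-prone.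

**Step 7**
Reactants: **9**; **10** 2-methyl-2-butene
Product: **11** sophoranone, (2S)-7-hydroxy-8-prenyl-2-(4-hydroxy-3,5-diprenylphenyl)chroman-4-one
Conditions: **10** (30 equiv), Hoveyda–Grubbs II (15 mol%), 1,4-benzoquinone (10 mol%), CH2Cl2, 40 °C, sealed tube, 18 h
Reagents that add atoms: 2-methyl-2-butene, CC=C(C)C
Why: Olefin cross-metathesis with the trisubstituted alkene partner converts each terminal allyl group into a prenyl group, with propene as the by-product. Benzoquinone suppresses Ru–H alkene isomerisation, and C2 is unaffected.

## Checks carried out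
- **Structure:** Compound 11 has the chromanone ring, 7-OH, 8-prenyl and the 4-hydroxy-3,5-diprenylphenyl group at C2. Its formula is C30H36O4, and it matches the target SMILES.
- **Stereochemistry:** C2 is never touched. The CIP priorities (O > aryl > CH2 > H) are the same in every intermediate, so all are (S).
- **Functional groups:** The MOM ether survives the basic alkylation and thermal Claisen steps. The acid in step 6 is mild enough to spare the allyl groups and the flavanone, and the free phenols are tolerated in the metathesis.

## Compound list
1 | (2S)-7,4'-dihydroxyflavanone (liquiritigenin) | Oc1ccc(cc1)[C@@H]2CC(=O)c3ccc(O)cc3O2 | starting material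
2 | allyl bromide | C=CCBr | starting material (reagent)
3 | (2S)-7-allyloxy-2-(4-allyloxyphenyl)chroman-4-one | C=CCOc1ccc(cc1)[C@@H]2CC(=O)c3ccc(OCC=C)cc3O2 | intermediate
4 | (2S)-8-allyl-2-(3-allyl-4-hydroxyphenyl)-7-hydroxychroman-4-one | C=CCc1cc(ccc1O)[C@@H]2CC(=O)c3ccc(O)c(CC=C)c3O2 | intermediate
5 | chloromethyl methyl ether | COCCl | starting material (reagent)
6 | 7-MOM ether of 4 | C=CCc1cc(ccc1O)[C@@H]2CC(=O)c3ccc(OCOC)c(CC=C)c3O2 | intermediate
7 | 4'-O-allyl ether of 6 | C=CCc1cc(ccc1OCC=C)[C@@H]2CC(=O)c3ccc(OCOC)c(CC=C)c3O2 | intermediate
8 | (2S)-8-allyl-2-(3,5-diallyl-4-hydroxyphenyl)-7-MOM-oxychroman-4-one | C=CCc1cc(cc(CC=C)c1O)[C@@H]2CC(=O)c3ccc(OCOC)c(CC=C)c3O2 | intermediate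
9 | (2S)-8-allyl-2-(3,5-diallyl-4-hydroxyphenyl)-7-hydroxychroman-4-one | C=CCc1cc(cc(CC=C)c1O)[C@@H]2CC(=O)c3ccc(O)c(CC=C)c3O2 | intermediate
10 | 2-methyl-2-butene | CC=C(C)C | starting material (reagent)
11 | sophoranone | CC(C)=CCc1cc(cc(CC=C(C)C)c1O)[C@@H]2CC(=O)c3ccc(O)c(CC=C(C)C)c3O2 | target

**Total steps:** 7. **Longest linear sequence:** 7 steps, from compound 1.

## Three steps most likely to fail
1. **Step 7, triple cross-metathesis:** it may stop at partial conversion or give isomerised propenyl by-products. Fallback: make the prenyl groups directly in the Claisen steps by using aryl 1,1-dimethylallyl ethers (from 3-chloro-3-methylbut-1-yne propargylation and partial hydrogenation). This replaces allyl with a different Claisen substrate and removes the metathesis.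
2. **Step 3, selective MOM protection of 7-OH in the presence of the similarly hindered 4'-OH:** it may give bis-MOM product or the wrong mono-ether. Fallback: change the order. Mask the unhindered 7-OH of 1 as MOM first, do both B-ring allylation/Claisen rounds, then deprotect, allylate and rearrange at C8 last. Selectivity is easier at that stage, but the route is two steps longer.
3. **Steps 2 and 5, thermal Claisen:** the C6/C8 regioselectivity may be poor, and the flavanone C2 may racemise at about 200 °C through reversible ring opening to the chalcone. Fallback: use BCl3-promoted Claisen rearrangement at −78 °C to 0 °C, which avoids the high-temperature manifold entirely (step 2 substrate only, since the MOM ether in step 5 would not survive BCl3).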